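**Retrosynthetic overview**

1. The target comes from the cis-(3S,4S)-isoflavan-4-ol that already carries ring D, by oxidation at C4 and then desilylation; the enolisable ketone exists only in the last two buffered steps.
2. Ring D is made by an aromatic propargyl Claisen / 1,5-H shift / oxa-6π cascade of the O4' 1,1-dimethylpropargyl ether. The plan rests on ring D being a 2,2-dimethyl-2H-pyran fused across C4'–C5' of ring B while C3' bears oxygen, so C5' is the only free carbon ortho to O4'; with C4 held as an sp3 carbinol, C3 cannot enolise while heated.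
3. C3 and C4 are set together by asymmetric transfer hydrogenation of the racemic isoflavanone under dynamic kinetic resolution; ring C comes from a 2'-hydroxydeoxybenzoin and formaldehyde (Mannich / oxa-Michael).
4. The deoxybenzoin comes from palladium-catalysed α-arylation of the bis-MOM acetophenone with an aryl bromide made from 5-bromo-2-hydroxybenzaldehyde (benzylation, Baeyer–Villiger, MOM). O4' is then freed and propargylated while O3' still carries MOM, and the silyl groups go on afterwards, so silicon cannot shift between the catechol oxygens and no alkyne meets palladium.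
5. Ring order: rings A and B are bought, ring C closes in step 10, ring D in step 12.

Key step: step 12

Remark on the chemistry: in the cis-isoflavan-4-ol with the target's 3S centre, hydroxyl and aryl lie on the same face and the descriptors are (3S,4S); C4 is a temporary stereocentre removed in step 13, and every C3-containing compound before step 11 is racemic by design.

**Route**

Step 1
Reactants: 1 2',4'-dihydroxy-6'-methoxyacetophenone
Product: 2 1-[2-methoxy-4,6-bis(methoxymethoxy)phenyl]ethan-1-one
Conditions: MOMCl, NaH, DMF, 0 °C to rt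
Reagents that add atoms: chloromethyl methyl ether (MOMCl), COCCl
Why: Williamson-type O-alkylation of both sodium phenoxides, including the hydrogen-bonded 2'-oxygen, gives the bis-acetal and leaves the methyl ketone free for enolate chemistry in step 5.

Step 2
Reactants: 3 5-bromo-2-hydroxybenzaldehyde
Product: 4 2-(benzyloxy)-5-bromobenzaldehyde
Conditions: BnBr, K2CO3, DMF, rt
Reagents that add atoms: benzyl bromide, BrCc1ccccc1
Why: Williamson ether synthesis on the acidic salicylaldehyde phenol marks the oxygen para to bromine (the later O4') with a group removable by hydrogenolysis.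

Step 3
Reactants: 4 2-(benzyloxy)-5-bromobenzaldehyde
Product: 6 2-(benzyloxy)-5-bromophenol, via aryl formate 5 (not isolated)
Conditions: mCPBA, CH2Cl2, rt; aq. NaHCO3/Na2S2O3 wash; then K2CO3 (cat.), MeOH, rt
Reagents that add atoms: 3-chloroperoxybenzoic acid (mCPBA), OOC(=O)c1cccc(Cl)c1
Why: Baeyer–Villiger (Dakin-type) oxidation, in which the electron-rich ortho-alkoxyaryl group migrates in the Criegee intermediate to give the formate, followed by methanolysis, turns the formyl carbon's position into the oxygen that becomes O3'.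

Step 4
Reactants: 6 2-(benzyloxy)-5-bromophenol
Product: 7 1-(benzyloxy)-4-bromo-2-(methoxymethoxy)benzene
Conditions: MOMCl, i-Pr2NEt, CH2Cl2, 0 °C to rt
Reagents that add atoms: chloromethyl methyl ether (MOMCl), COCCl
Why: O-alkylation of the phenol to the MOM acetal puts on O3' a group that cannot migrate to the neighbouring oxygen when O4' is later freed as a phenoxide.

Step 5
Reactants: 2 1-[2-methoxy-4,6-bis(methoxymethoxy)phenyl]ethan-1-one; 7 1-(benzyloxy)-4-bromo-2-(methoxymethoxy)benzene
Product: 8 2-[4-(benzyloxy)-3-(methoxymethoxy)phenyl]-1-[2-methoxy-4,6-bis(methoxymethoxy)phenyl]ethan-1-one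
Conditions: Pd2(dba)3 (cat.), Xantphos, NaOt-Bu, THF, 70 °C
Reagents that add atoms: none
Why: Buchwald–Hartwig-type α-arylation of the methyl ketone enolate (oxidative addition of the aryl bromide to zerovalent palladium, enolate transfer, reductive elimination) should give the monoarylated deoxybenzoin, since the wide-bite-angle ligand disfavours a second arylation and the substrate holds no silyl ether and no alkyne.

Step 6
Reactants: 8 2-[4-(benzyloxy)-3-(methoxymethoxy)phenyl]-1-[2-methoxy-4,6-bis(methoxymethoxy)phenyl]ethan-1-one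
Product: 9 2-[4-hydroxy-3-(methoxymethoxy)phenyl]-1-[2-methoxy-4,6-bis(methoxymethoxy)phenyl]ethan-1-one
Conditions: H2 (1 atm), Pd/C (palladium on carbon), EtOAc, rt
Reagents that add atoms: none
Why: catalytic hydrogenolysis cleaves only the benzyl aryl ether, because the doubly ortho-substituted aryl ketone and the MOM acetals are inert under neutral hydrogenation.

Step 7
Reactants: 9 2-[4-hydroxy-3-(methoxymethoxy)phenyl]-1-[2-methoxy-4,6-bis(methoxymethoxy)phenyl]ethan-1-one; 10 3-chloro-3-methylbut-1-yne
Product: 11 1-[2-methoxy-4,6-bis(methoxymethoxy)phenyl]-2-[3-(methoxymethoxy)-4-(2-methylbut-3-yn-2-yloxy)phenyl]ethan-1-one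
Conditions: DBU, CuCl2·2H2O (cat.), MeCN, 0 °C to rt
Reagents that add atoms: none
Why: copper-catalysed propargylic etherification (a copper acetylide ionises to an allenylidene-type electrophile that the phenoxide captures at the tertiary carbon) places the ether on O4' alone, because the neighbouring oxygen carries MOM and not silicon.

Step 8
Reactants: 11 1-[2-methoxy-4,6-bis(methoxymethoxy)phenyl]-2-[3-(methoxymethoxy)-4-(2-methylbut-3-yn-2-yloxy)phenyl]ethan-1-one
Product: 12 1-(2,4-dihydroxy-6-methoxyphenyl)-2-[3-hydroxy-4-(2-methylbut-3-yn-2-yloxy)phenyl]ethan-1-one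
Conditions: HCl (0.5 M), MeOH, 40 °C
Reagents that add atoms: none
Why: acid-catalysed acetal exchange with methanol removes the three MOM groups, while the tertiary propargylic aryl ether, whose cation is destabilised by the alkyne, should ionise far more slowly and survive.

Step 9
Reactants: 12 1-(2,4-dihydroxy-6-methoxyphenyl)-2-[3-hydroxy-4-(2-methylbut-3-yn-2-yloxy)phenyl]ethan-1-one
Product: 13 1-[2-hydroxy-6-methoxy-4-(triisopropylsilyloxy)phenyl]-2-[4-(2-methylbut-3-yn-2-yloxy)-3-(triisopropylsilyloxy)phenyl]ethan-1-one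
Conditions: TIPSCl, imidazole, DMF, 0 °C to rt
Reagents that add atoms: chlorotriisopropylsilane (TIPSCl), CC(C)[Si](Cl)(C(C)C)C(C)C
Why: imidazole-mediated silylation takes the two unhindered phenols, whereas the 2'-OH that is hydrogen-bonded to the ketone resists the bulky chlorosilane and stays free for ring closure.

Step 10
Reactants: 13 1-[2-hydroxy-6-methoxy-4-(triisopropylsilyloxy)phenyl]-2-[4-(2-methylbut-3-yn-2-yloxy)-3-(triisopropylsilyloxy)phenyl]ethan-1-one
Product: 16 rac-5-methoxy-3-[4-(2-methylbut-3-yn-2-yloxy)-3-(triisopropylsilyloxy)phenyl]-7-(triisopropylsilyloxy)chroman-4-one, via Mannich base 14 (not isolated), via enone 15 (not isolated)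
Conditions: (CH2O)n, Et2NH, i-PrOH, 60 °C
Reagents that add atoms: paraformaldehyde (formaldehyde source), C=O
Why: Mannich aminomethylation at the benzylic α-carbon, loss of Et2NH to the 2-arylpropenone and 6-endo-trig oxa-Michael addition of the 2'-phenol close ring C, and C3 is formed racemic, which is what the next step requires.

Step 11
Reactants: 16 rac-5-methoxy-3-[4-(2-methylbut-3-yn-2-yloxy)-3-(triisopropylsilyloxy)phenyl]-7-(triisopropylsilyloxy)chroman-4-one
Product: 17 (3S,4S)-5-methoxy-3-[4-(2-methylbut-3-yn-2-yloxy)-3-(triisopropylsilyloxy)phenyl]-7-(triisopropylsilyloxy)chroman-4-ol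
Conditions: RuCl(p-cymene)[(S,S)-TsDPEN] (cat.), HCO2H/Et3N (2:5), EtOAc, 40 °C
Reagents that add atoms: none
Why: Noyori asymmetric transfer hydrogenation under dynamic kinetic resolution, in which Et3N equilibrates the ketone enantiomers through the enol, the (S,S)-catalyst delivers hydride to the carbonyl face that gives the 4S carbinol, and only the 3S ketone accepts it anti to its C3 aryl group, should give the cis-(3S,4S) alcohol.

Step 12
Reactants: 17 (3S,4S)-5-methoxy-3-[4-(2-methylbut-3-yn-2-yloxy)-3-(triisopropylsilyloxy)phenyl]-7-(triisopropylsilyloxy)chroman-4-ol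
Product: 21 (3S,4S)-3-[2,2-dimethyl-8-(triisopropylsilyloxy)-2H-chromen-6-yl]-5-methoxy-7-(triisopropylsilyloxy)chroman-4-ol, via allenyl cyclohexadienone 18 (not isolated), via ortho-allenylphenol 19 (not isolated), via ortho-quinone methide 20 (not isolated)
Conditions: PhNEt2 (5 equiv), o-xylene, 140–150 °C, sealed tube, Ar
Reagents that add atoms: none
Why: Heating starts an aromatic propargyl Claisen rearrangement, a suprafacial [3,3] shift that joins the alkyne terminus to C5' and gives the allenyl cyclohexadienone, which enolises to the ortho-allenylphenol; a 1,5-hydrogen shift from the phenol to the central allene carbon then gives the (Z)-ortho-quinone methide, and its oxa-6π electrocyclisation forms the O–C(CH3)2 bond. The closest known reaction type is the thermal conversion of aryl 1,1-dimethylpropargyl ethers into 2,2-dimethyl-2H-chromenes. Ring D, the six-membered 2H-pyran, is closed by this thermal disrotatory 6π electrocyclisation of the 1-oxatriene, driven by rearomatisation of ring B. No stereocentre is created, and C3 cannot epimerise because C4 is an sp3 carbinol and no enol can form. The step needs regioselectivity between the two carbons ortho to O4', which the silyloxy group on C3' secures since only at C5' can the dienone tautomerise (a shift to C3' can only revert), and it needs the electron-rich benzylic C4 carbinol to survive, which the acid-free, amine-buffered medium is meant to secure.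

Step 13
Reactants: 21 (3S,4S)-3-[2,2-dimethyl-8-(triisopropylsilyloxy)-2H-chromen-6-yl]-5-methoxy-7-(triisopropylsilyloxy)chroman-4-ol
Product: 22 (3S)-3-[2,2-dimethyl-8-(triisopropylsilyloxy)-2H-chromen-6-yl]-5-methoxy-7-(triisopropylsilyloxy)chroman-4-one
Conditions: Dess–Martin periodinane, NaHCO3, CH2Cl2, 0 °C to rt
Reagents that add atoms: none
Why: Dess–Martin oxidation (alcohol–acetate exchange at iodine, then intramolecular removal of the carbinol hydrogen) regenerates the ketone, and the solid hydrogencarbonate buffer takes up acetic acid without enolising the new α-aryl ketone, so 3S should be carried over unchanged.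

Step 14
Reactants: 22 (3S)-3-[2,2-dimethyl-8-(triisopropylsilyloxy)-2H-chromen-6-yl]-5-methoxy-7-(triisopropylsilyloxy)chroman-4-one
Product: 23 (3S)-7-hydroxy-3-(8-hydroxy-2,2-dimethyl-2H-chromen-6-yl)-5-methoxychroman-4-one (CNP0113665.1)
Conditions: HF·pyridine, pyridine, THF, 0 °C to rt
Reagents that add atoms: none
Why: fluoride-driven cleavage of both aryl silyl ethers in a pyridine-buffered, weakly acidic medium should free the two phenols without enolising C3 or adding to the chromene double bond.

**Compound list**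

1 | 2',4'-dihydroxy-6'-methoxyacetophenone | CC(=O)c1c(O)cc(O)cc1OC | starting material
2 | 1-[2-methoxy-4,6-bis(methoxymethoxy)phenyl]ethan-1-one | CC(=O)c1c(OCOC)cc(OCOC)cc1OC | intermediate
3 | 5-bromo-2-hydroxybenzaldehyde | O=Cc1cc(Br)ccc1O | starting material
4 | 2-(benzyloxy)-5-bromobenzaldehyde | O=Cc1cc(Br)ccc1OCc1ccccc1 | intermediate
5 | 2-(benzyloxy)-5-bromophenyl formate (not isolated) | O=COc1cc(Br)ccc1OCc1ccccc1 | intermediate
6 | 2-(benzyloxy)-5-bromophenol | Oc1cc(Br)ccc1OCc1ccccc1 | intermediate
7 | 1-(benzyloxy)-4-bromo-2-(methoxymethoxy)benzene | COCOc1cc(Br)ccc1OCc1ccccc1 | intermediate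
8 | 2-[4-(benzyloxy)-3-(methoxymethoxy)phenyl]-1-[2-methoxy-4,6-bis(methoxymethoxy)phenyl]ethan-1-one | COCOc1cc(OCOC)cc(OC)c1C(=O)Cc1ccc(OCc2ccccc2)c(OCOC)c1 | intermediate
9 | 2-[4-hydroxy-3-(methoxymethoxy)phenyl]-1-[2-methoxy-4,6-bis(methoxymethoxy)phenyl]ethan-1-one | COCOc1cc(OCOC)cc(OC)c1C(=O)Cc1ccc(O)c(OCOC)c1 | intermediate
10 | 3-chloro-3-methylbut-1-yne | CC(C)(Cl)C#C | starting material
11 | 1-[2-methoxy-4,6-bis(methoxymethoxy)phenyl]-2-[3-(methoxymethoxy)-4-(2-methylbut-3-yn-2-yloxy)phenyl]ethan-1-one | COCOc1cc(OCOC)cc(OC)c1C(=O)Cc1ccc(OC(C)(C)C#C)c(OCOC)c1 | intermediate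
12 | 1-(2,4-dihydroxy-6-methoxyphenyl)-2-[3-hydroxy-4-(2-methylbut-3-yn-2-yloxy)phenyl]ethan-1-one | COc1cc(O)cc(O)c1C(=O)Cc1ccc(OC(C)(C)C#C)c(O)c1 | intermediate
13 | 1-[2-hydroxy-6-methoxy-4-(triisopropylsilyloxy)phenyl]-2-[4-(2-methylbut-3-yn-2-yloxy)-3-(triisopropylsilyloxy)phenyl]ethan-1-one | COc1cc(O[Si](C(C)C)(C(C)C)C(C)C)cc(O)c1C(=O)Cc1ccc(OC(C)(C)C#C)c(O[Si](C(C)C)(C(C)C)C(C)C)c1 | intermediate
14 | 3-(diethylamino)-1-[2-hydroxy-6-methoxy-4-(triisopropylsilyloxy)phenyl]-2-[4-(2-methylbut-3-yn-2-yloxy)-3-(triisopropylsilyloxy)phenyl]propan-1-one, Mannich base (not isolated) | COc1cc(O[Si](C(C)C)(C(C)C)C(C)C)cc(O)c1C(=O)C(CN(CC)CC)c1ccc(OC(C)(C)C#C)c(O[Si](C(C)C)(C(C)C)C(C)C)c1 | intermediate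
15 | 1-[2-hydroxy-6-methoxy-4-(triisopropylsilyloxy)phenyl]-2-[4-(2-methylbut-3-yn-2-yloxy)-3-(triisopropylsilyloxy)phenyl]prop-2-en-1-one, enone (not isolated) | COc1cc(O[Si](C(C)C)(C(C)C)C(C)C)cc(O)c1C(=O)C(=C)c1ccc(OC(C)(C)C#C)c(O[Si](C(C)C)(C(C)C)C(C)C)c1 | intermediate
16 | rac-5-methoxy-3-[4-(2-methylbut-3-yn-2-yloxy)-3-(triisopropylsilyloxy)phenyl]-7-(triisopropylsilyloxy)chroman-4-one | COc1cc(O[Si](C(C)C)(C(C)C)C(C)C)cc2c1C(=O)C(c1ccc(OC(C)(C)C#C)c(O[Si](C(C)C)(C(C)C)C(C)C)c1)CO2 | intermediate
17 | (3S,4S)-5-methoxy-3-[4-(2-methylbut-3-yn-2-yloxy)-3-(triisopropylsilyloxy)phenyl]-7-(triisopropylsilyloxy)chroman-4-ol (cis) | COc1cc(O[Si](C(C)C)(C(C)C)C(C)C)cc2c1[C@@H](O)[C@@H](c1ccc(OC(C)(C)C#C)c(O[Si](C(C)C)(C(C)C)C(C)C)c1)CO2 | intermediate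
18 | allenyl cyclohexadienone from the [3,3] shift, 3-methylbuta-1,2-dienyl group on sp3 C5' (not isolated) | COc1cc(O[Si](C(C)C)(C(C)C)C(C)C)cc2c1[C@@H](O)[C@@H](C1=CC(C=C=C(C)C)C(=O)C(O[Si](C(C)C)(C(C)C)C(C)C)=C1)CO2 | intermediate
19 | ortho-allenylphenol, 4'-OH and 5'-(3-methylbuta-1,2-dienyl) (not isolated) | COc1cc(O[Si](C(C)C)(C(C)C)C(C)C)cc2c1[C@@H](O)[C@@H](c1cc(O[Si](C(C)C)(C(C)C)C(C)C)c(O)c(C=C=C(C)C)c1)CO2 | intermediate
20 | ortho-quinone methide, 4'-oxo and 5'-(3-methylbut-2-enylidene) (not isolated) | COc1cc(O[Si](C(C)C)(C(C)C)C(C)C)cc2c1[C@@H](O)[C@@H](C1=CC(=CC=C(C)C)C(=O)C(O[Si](C(C)C)(C(C)C)C(C)C)=C1)CO2 | intermediate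
21 | (3S,4S)-3-[2,2-dimethyl-8-(triisopropylsilyloxy)-2H-chromen-6-yl]-5-methoxy-7-(triisopropylsilyloxy)chroman-4-ol | COc1cc(O[Si](C(C)C)(C(C)C)C(C)C)cc2c1[C@@H](O)[C@@H](c1cc(O[Si](C(C)C)(C(C)C)C(C)C)c3c(c1)C=CC(C)(C)O3)CO2 | intermediate
22 | (3S)-3-[2,2-dimethyl-8-(triisopropylsilyloxy)-2H-chromen-6-yl]-5-methoxy-7-(triisopropylsilyloxy)chroman-4-one | COc1cc(O[Si](C(C)C)(C(C)C)C(C)C)cc2c1C(=O)[C@@H](c1cc(O[Si](C(C)C)(C(C)C)C(C)C)c3c(c1)C=CC(C)(C)O3)CO2 | intermediate
23 | (3S)-7-hydroxy-3-(8-hydroxy-2,2-dimethyl-2H-chromen-6-yl)-5-methoxychroman-4-one (CNP0113665.1) | COc1cc(O)cc2c1C(=O)[C@@H](c1cc(O)c3c(c1)C=CC(C)(C)O3)CO2 | target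

**Step count**

Total: 14 steps. Longest linear sequence: 13 steps (from 3 through steps 2–14; the ring A branch from 1 joins at step 5).

**Steps most likely to fail**

Step 12. At 140–150 °C the very electron-rich benzylic C4 carbinol may ionise and dehydrate to the isoflav-3-ene, which would erase both stereocentres, or the free hydroxyl may add to the ortho-quinone methide faster than the electrocyclisation. The fallback sets out from racemic ketone 16 and runs the same thermal cascade (PhNEt2, o-xylene, 140 °C) there, where no carbinol and no stereochemical information are at risk, to give rac-3-[2,2-dimethyl-8-(triisopropylsilyloxy)-2H-chromen-6-yl]-5-methoxy-7-(triisopropylsilyloxy)chroman-4-one F1. The transfer hydrogenation of step 11 (RuCl(p-cymene)[(S,S)-TsDPEN], HCO2H/Et3N, EtOAc, 40 °C) is then applied to F1, whose chromene double bond is not a substrate for the ruthenium hydride, and the route is rejoined at 21.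

Step 11. Hydride transfer to the doubly ortho-substituted, strongly donor-substituted carbonyl may be slow, or the terminal alkyne may bind ruthenium, so that conversion stalls or reduction and enolisation fall out of step and selectivity erodes. The fallback sets out from 16 and uses a Corey–Bakshi–Shibata reduction as a kinetic resolution: (R)-2-methyl-CBS-oxazaborolidine with catecholborane in toluene at −40 °C, stopped near half conversion, then aqueous work-up. Catecholborane is chosen because it does not hydroborate the alkyne at this temperature. The 3S ketone is the matched substrate, since reagent control toward 4S and hydride approach anti to the C3 aryl group coincide, and it should give 17 directly, where the route is rejoined. The unreacted, 3R-enriched ketone is stirred with Et3N to racemise it and is used again as 16.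

Step 10. The product still has an acidic C3–H and may take up a second formaldehyde unit, and the amine in an alcohol may strip the aryl silyl ether that sits para to the ketone. The fallback sets out from 13 and heats it with N,N-dimethylformamide dimethyl acetal in toluene at 80 °C. This should give 3-(dimethylamino)-1-[2-hydroxy-6-methoxy-4-(triisopropylsilyloxy)phenyl]-2-[4-(2-methylbut-3-yn-2-yloxy)-3-(triisopropylsilyloxy)phenyl]prop-2-en-1-one, the enaminone F2, which is not isolated and cyclises with loss of dimethylamine to 5-methoxy-3-[4-(2-methylbut-3-yn-2-yloxy)-3-(triisopropylsilyloxy)phenyl]-7-(triisopropylsilyloxy)-4H-chromen-4-one, the isoflavone F3. Conjugate reduction of F3 with LiBH(s-Bu)3 in THF at −78 °C, followed by a water quench of the enolate, returns the route to 16.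

**Further compounds**

F1 | step 12 | rac-3-[2,2-dimethyl-8-(triisopropylsilyloxy)-2H-chromen-6-yl]-5-methoxy-7-(triisopropylsilyloxy)chroman-4-one | COc1cc(O[Si](C(C)C)(C(C)C)C(C)C)cc2c1C(=O)C(c1cc(O[Si](C(C)C)(C(C)C)C(C)C)c3c(c1)C=CC(C)(C)O3)CO2
F0 | step 11 | none | none
F2 | step 10 | 3-(dimethylamino)-1-[2-hydroxy-6-methoxy-4-(triisopropylsilyloxy)phenyl]-2-[4-(2-methylbut-3-yn-2-yloxy)-3-(triisopropylsilyloxy)phenyl]prop-2-en-1-one (enaminone, not isolated) | COc1cc(O[Si](C(C)C)(C(C)C)C(C)C)cc(O)c1C(=O)C(=CN(C)C)c1ccc(OC(C)(C)C#C)c(O[Si](C(C)C)(C(C)C)C(C)C)c1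
F3 | step 10 | 5-methoxy-3-[4-(2-methylbut-3-yn-2-yloxy)-3-(triisopropylsilyloxy)phenyl]-7-(triisopropylsilyloxy)-4H-chromen-4-one (isoflavone) | COc1cc(O[Si](C(C)C)(C(C)C)C(C)C)cc2occ(-c3ccc(OC(C)(C)C#C)c(O[Si](C(C)C)(C(C)C)C(C)C)c3)c(=O)c12
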